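**Retrosynthetic overview**

- The strategy rests on C8, the tertiary carbinol carbon that carries the OH, the 2-hydroxy-4-methylphenyl ring and two CH2O–acyl arms (C9, C10). Both arms are at the alcohol oxidation level and differ only in their acyl groups, so they can descend from two enantiotopic CO2Et groups on one carbon.
- Target 16 ⇐ acetonide diester 15 (ketal hydrolysis) ⇐ stepwise acylation of the two arms, kept apart by a TBDPS ether (isobutyrate on the ester-derived arm, (S)-2-methylbutanoate on the arm made in the key step).
- Hydroxy ester 9 ⇐ desymmetrising mono-reduction of the ketal-protected aryl(oxy)malonate 6, which sets C8.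
- 6 ⇐ ketalisation of hydroxymalonate 4 with 2,2-dimethoxypropane ⇐ ortho-hydroxyalkylation of m-cresol with diethyl ketomalonate (aryl–C8 bond).
- Rings: the aromatic ring comes from m-cresol; the only ring formed is the temporary 1,3-dioxine ring (step 2), which is opened again in the last step.

Key step: step 3

Remark: the sense in which the zinc catalyst selects between the two ester groups of 6 cannot be predicted with certainty; the ligand antipode that leads to (R)-9 is assumed to be used, both antipodes being accessible from the two enantiomers of pipecolic acid.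

**Route**

Step 1
Reactants: 1 m-cresol; 2 diethyl ketomalonate
Product: 4 diethyl 2-hydroxy-2-(2-hydroxy-4-methylphenyl)propanedioate, via bromomagnesium 3-methylphenoxide 3 (not isolated)
Conditions: EtMgBr (1.0 equiv), Et2O, 0 °C; solvent exchange to toluene; 2 (1.2 equiv), 0 °C → rt; cold 1 M HCl quench
Reagents that add atoms: ethylmagnesium bromide, CC[Mg]Br (its Mg and Br are carried only by 3 and leave on work-up)
Why: The bromomagnesium phenoxide holds the highly electrophilic central carbonyl of 2 on magnesium next to the ring, so this chelation-directed Friedel–Crafts hydroxyalkylation (Casiraghi-type ortho-hydroxyalkylation of a magnesium phenoxide) should attack only ortho to oxygen, and of the two ortho sites the one para to the methyl group is far less hindered than the one between OH and CH3.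

Step 2
Reactants: 4 diethyl 2-hydroxy-2-(2-hydroxy-4-methylphenyl)propanedioate; 5 2,2-dimethoxypropane
Product: 6 diethyl 2,2,7-trimethyl-4H-1,3-benzodioxine-4,4-dicarboxylate
Conditions: 5 (5 equiv), PPTS (10 mol %), CH2Cl2, 5 Å MS, rt → 40 °C
Reagents that add atoms: 2,2-dimethoxypropane (5), COC(C)(C)OC
Why: Acid-catalysed transketalisation should tie the phenol and the tertiary hydroxyl of the 2-hydroxybenzyl alcohol unit into the six-membered acetonide (the 1,3-benzodioxine ring familiar from saligenin-type diols), and a weak acid near room temperature with sieves taking up methanol should keep this ahead of lactonisation of the phenol onto an ester.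

Step 3
Reactants: 6 diethyl 2,2,7-trimethyl-4H-1,3-benzodioxine-4,4-dicarboxylate
Product: 9 ethyl (R)-4-(hydroxymethyl)-2,2,7-trimethyl-4H-1,3-benzodioxine-4-carboxylate, via aldehyde ester 7 (not isolated), via triethoxysilyl ether 8 (not isolated)
Conditions: ZnEt2 (10 mol %), chiral 2,6-bis{[2-(diarylhydroxymethyl)piperidin-1-yl]methyl}-4-methylphenol ligand (5 mol %), (EtO)3SiH (3 equiv), THF, 0 °C → rt; then K2CO3 (cat.), EtOH/H2O, 0 °C
Reagents that add atoms: triethoxysilane, CCO[SiH](OCC)OCC (its silicon is carried only by 8 and leaves on hydrolysis; 9 gains hydrogen only)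
Why: ZnEt2 and the tetradentate ligand form a dinuclear zinc alkoxide that the silane converts into a Zn–H species; one zinc binds an ester carbonyl of 6 as a Lewis acid (the adjacent ring oxygen O3 offering a second contact) while hydride is delivered, the zinc hemiacetalate loses ethoxide to give aldehyde 7, and 7 is reduced much faster than the remaining ester to silyl ether 8, which mild hydrolysis converts into 9. The closest known reaction type is the dinuclear-zinc-catalysed desymmetrising hydrosilylation of α,α-disubstituted malonic esters to α-quaternary β-hydroxy esters, which tolerates α-heteroatom substituents. No ring is closed in this step. The C4 stereocentre (C8 of the target) is set by the catalyst's choice between the two enantiotopic CO2Et groups, which it reads from the flat aryl carbon C4a against the ketal oxygen O3, both held in fixed positions by the benzodioxine ring. The step needs enantiotopic-group selectivity and a stop at mono-reduction: the first is secured by the strong steric and electronic contrast between aryl and oxygen on the rigid ring, the second by the rate gap between the aldehyde and the second, now more hindered ester. The ketal also keeps the phenol and the tertiary hydroxyl from consuming Zn–H or lactonising.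

Step 4
Reactants: 9 ethyl (R)-4-(hydroxymethyl)-2,2,7-trimethyl-4H-1,3-benzodioxine-4-carboxylate
Product: 10 ethyl (R)-4-{[(tert-butyldiphenylsilyl)oxy]methyl}-2,2,7-trimethyl-4H-1,3-benzodioxine-4-carboxylate
Conditions: TBDPSCl (1.2 equiv), imidazole (2.5 equiv), DMF, rt
Reagents that add atoms: tert-butyl(chloro)diphenylsilane, CC(C)(C)[Si](Cl)(c1ccccc1)c1ccccc1
Why: Silylation of the primary neopentyl-type alcohol with a silyl chloride and imidazole is standard, and the bulky TBDPS group is chosen because it is slow to shift to a neighbouring oxygen once the second arm is freed.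

Step 5
Reactants: 10 ethyl (R)-4-{[(tert-butyldiphenylsilyl)oxy]methyl}-2,2,7-trimethyl-4H-1,3-benzodioxine-4-carboxylate
Product: 11 [(S)-4-{[(tert-butyldiphenylsilyl)oxy]methyl}-2,2,7-trimethyl-4H-1,3-benzodioxin-4-yl]methanol
Conditions: DIBAL-H (3 equiv), CH2Cl2, −78 → 0 °C; Rochelle salt work-up
Reagents that add atoms: none
Why: DIBAL-H reduction of the remaining ethyl ester to the primary alcohol should proceed at low temperature, where the aluminium alkoxide formed is too weakly basic to trigger a 1,5-silyl shift that would exchange the two arms, and the ketal and silyl ether are inert to the reagent (the descriptor changes only through CIP priorities).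

Step 6
Reactants: 11 [(S)-4-{[(tert-butyldiphenylsilyl)oxy]methyl}-2,2,7-trimethyl-4H-1,3-benzodioxin-4-yl]methanol
Product: 12 [(S)-4-{[(tert-butyldiphenylsilyl)oxy]methyl}-2,2,7-trimethyl-4H-1,3-benzodioxin-4-yl]methyl 2-methylpropanoate
Conditions: i-PrCOCl (1.5 equiv), pyridine, DMAP (cat.), CH2Cl2, 0 °C → rt
Reagents that add atoms: isobutyryl chloride, CC(C)C(Cl)=O
Why: Acylation of a primary alcohol with an acid chloride under pyridine/DMAP catalysis (nucleophilic acyl substitution) is reliable even at a neopentyl-type position and touches neither the silyl ether nor the ketal.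

Step 7
Reactants: 12 [(S)-4-{[(tert-butyldiphenylsilyl)oxy]methyl}-2,2,7-trimethyl-4H-1,3-benzodioxin-4-yl]methyl 2-methylpropanoate
Product: 13 [(R)-4-(hydroxymethyl)-2,2,7-trimethyl-4H-1,3-benzodioxin-4-yl]methyl 2-methylpropanoate
Conditions: HF·pyridine, pyridine, THF, 0 °C → rt
Reagents that add atoms: none
Why: Buffered HF·pyridine cleaves the Si–O bond by fluoride attack at silicon under weakly acidic conditions, so no free alkoxide appears that could pull the isobutyryl group across to the other arm, and the acetonide and the ester should remain untouched.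

Step 8
Reactants: 13 [(R)-4-(hydroxymethyl)-2,2,7-trimethyl-4H-1,3-benzodioxin-4-yl]methyl 2-methylpropanoate; 14 (S)-2-methylbutanoic acid
Product: 15 [(S)-2,2,7-trimethyl-4-{[(2-methylpropanoyl)oxy]methyl}-4H-1,3-benzodioxin-4-yl]methyl (S)-2-methylbutanoate
Conditions: 14 (1.5 equiv), DCC (1.5 equiv), DMAP (0.1 equiv), CH2Cl2, 0 °C → rt
Reagents that add atoms: (S)-2-methylbutanoic acid (14), CC[C@H](C)C(=O)O
Why: Steglich esterification (DCC with a small amount of DMAP) joins the primary alcohol to the α-branched acid under near-neutral conditions at 0 °C, where the α-stereocentre brought in unchanged from the chiral-pool acid should not enolise and no acyl shift between the arms is expected.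

Step 9
Reactants: 15 [(S)-2,2,7-trimethyl-4-{[(2-methylpropanoyl)oxy]methyl}-4H-1,3-benzodioxin-4-yl]methyl (S)-2-methylbutanoate
Product: 16 (2S)-2-hydroxy-2-(2-hydroxy-4-methylphenyl)-3-[(2-methylpropanoyl)oxy]propyl (2S)-2-methylbutanoate (CNP0286200.1)
Conditions: AcOH/H2O (4:1), 50 °C
Reagents that add atoms: none
Why: Acid-catalysed ketal hydrolysis should open the 2,2-dimethyl-1,3-benzodioxine through the oxocarbenium ion at the acetonide carbon (never at C8, so its configuration is kept), freeing the phenol and the tertiary alcohol while the two primary esters survive because ester hydrolysis is far slower in aqueous acetic acid.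

**Compound list**

1 | m-cresol | Cc1cccc(O)c1 | starting material
2 | diethyl ketomalonate | CCOC(=O)C(=O)C(=O)OCC | starting material
3 | bromomagnesium 3-methylphenoxide | Cc1cccc(O[Mg]Br)c1 | intermediate
4 | diethyl 2-hydroxy-2-(2-hydroxy-4-methylphenyl)propanedioate | CCOC(=O)C(O)(C(=O)OCC)c1ccc(C)cc1O | intermediate
5 | 2,2-dimethoxypropane | COC(C)(C)OC | starting material
6 | diethyl 2,2,7-trimethyl-4H-1,3-benzodioxine-4,4-dicarboxylate | CCOC(=O)C1(C(=O)OCC)OC(C)(C)Oc2cc(C)ccc12 | intermediate
7 | ethyl (R)-4-formyl-2,2,7-trimethyl-4H-1,3-benzodioxine-4-carboxylate | O=C[C@]1(C(=O)OCC)OC(C)(C)Oc2cc(C)ccc12 | intermediate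
8 | ethyl (R)-2,2,7-trimethyl-4-{[(triethoxysilyl)oxy]methyl}-4H-1,3-benzodioxine-4-carboxylate | CCO[Si](OCC)(OCC)OC[C@]1(C(=O)OCC)OC(C)(C)Oc2cc(C)ccc12 | intermediate
9 | ethyl (R)-4-(hydroxymethyl)-2,2,7-trimethyl-4H-1,3-benzodioxine-4-carboxylate | OC[C@]1(C(=O)OCC)OC(C)(C)Oc2cc(C)ccc12 | intermediate
10 | ethyl (R)-4-{[(tert-butyldiphenylsilyl)oxy]methyl}-2,2,7-trimethyl-4H-1,3-benzodioxine-4-carboxylate | CC(C)(C)[Si](c3ccccc3)(c3ccccc3)OC[C@]1(C(=O)OCC)OC(C)(C)Oc2cc(C)ccc12 | intermediate
11 | [(S)-4-{[(tert-butyldiphenylsilyl)oxy]methyl}-2,2,7-trimethyl-4H-1,3-benzodioxin-4-yl]methanol | CC(C)(C)[Si](c3ccccc3)(c3ccccc3)OC[C@]1(CO)OC(C)(C)Oc2cc(C)ccc12 | intermediate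
12 | [(S)-4-{[(tert-butyldiphenylsilyl)oxy]methyl}-2,2,7-trimethyl-4H-1,3-benzodioxin-4-yl]methyl 2-methylpropanoate | CC(C)(C)[Si](c3ccccc3)(c3ccccc3)OC[C@]1(COC(=O)C(C)C)OC(C)(C)Oc2cc(C)ccc12 | intermediate
13 | [(R)-4-(hydroxymethyl)-2,2,7-trimethyl-4H-1,3-benzodioxin-4-yl]methyl 2-methylpropanoate | OC[C@]1(COC(=O)C(C)C)OC(C)(C)Oc2cc(C)ccc12 | intermediate
14 | (S)-2-methylbutanoic acid | CC[C@H](C)C(=O)O | starting material
15 | [(S)-2,2,7-trimethyl-4-{[(2-methylpropanoyl)oxy]methyl}-4H-1,3-benzodioxin-4-yl]methyl (S)-2-methylbutanoate | CC[C@H](C)C(=O)OC[C@]1(COC(=O)C(C)C)OC(C)(C)Oc2cc(C)ccc12 | intermediate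
16 | (2S)-2-hydroxy-2-(2-hydroxy-4-methylphenyl)-3-[(2-methylpropanoyl)oxy]propyl (2S)-2-methylbutanoate | CC[C@H](C)C(=O)OC[C@@](O)(COC(=O)C(C)C)c1ccc(C)cc1O | target

**Step count**

Total steps: 9. Longest linear sequence: 9 steps (1 → 16).

**Steps most likely to fail, with fallbacks**

Step 3 (key step). The catalyst may discriminate poorly between the two enantiotopic ester groups, or reduction may run on to the diol. The hydride desymmetrisation would then be replaced by an enzymatic one. Setting out from 6, pig liver esterase in phosphate buffer (pH 7–8, with a cosolvent) would hydrolyse one enantiotopic ester to (R)-4-(ethoxycarbonyl)-2,2,7-trimethyl-4H-1,3-benzodioxine-4-carboxylic acid F1, an isoenzyme with the required sense being selected. BH3·SMe2 in THF at 0 °C, which reduces a carboxylic acid in the presence of an ester, would then convert F1 into 9, where the route is rejoined.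

Step 2. Ring closure onto the hindered, electron-poor tertiary hydroxyl may be slower than acid-promoted lactonisation of the phenol onto one of the geminal esters. The ring would then be closed before the second ester exists. Setting out from 1, the bromomagnesium phenoxide 3 would be combined with ethyl glyoxylate in the same ortho-hydroxyalkylation to give racemic ethyl 2-hydroxy-2-(2-hydroxy-4-methylphenyl)acetate F2. Its more nucleophilic secondary hydroxyl should ketalise readily with 5 and PPTS to give racemic ethyl 2,2,7-trimethyl-4H-1,3-benzodioxine-4-carboxylate F3. Deprotonation of F3 with LiHMDS in THF at −78 °C and C-acylation of the α-alkoxy-α-aryl ester enolate with ethyl chloroformate would give 6, where the route is rejoined; the stereocentre of F3 is erased in this step, so its racemic nature is of no consequence.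

Step 7. Any alkoxide character during desilylation could trigger a 1,3-O→O shift of the isobutyryl group between the two arms (and, one stage earlier, a silyl shift in 11); either process exchanges the arms and erodes the configuration at C8. The silyl ether would then be replaced by a benzyl ether that is removed by neutral hydrogenolysis. Setting out from 9, 2-benzyloxy-1-methylpyridinium triflate with MgO in PhCF3 at 85 °C (neutral benzylation, no alkoxide and hence no retro-aldol) would give ethyl (R)-4-[(benzyloxy)methyl]-2,2,7-trimethyl-4H-1,3-benzodioxine-4-carboxylate F4. DIBAL-H reduction as in step 5 would give [(S)-4-[(benzyloxy)methyl]-2,2,7-trimethyl-4H-1,3-benzodioxin-4-yl]methanol F5, and acylation as in step 6 would give [(R)-4-[(benzyloxy)methyl]-2,2,7-trimethyl-4H-1,3-benzodioxin-4-yl]methyl 2-methylpropanoate F6. Hydrogenolysis of F6 (H2, Pd/C, EtOAc, rt) would release 13 without any base or fluoride, and the route is rejoined at 13.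

**Further compounds**

F1 | step 3 | (R)-4-(ethoxycarbonyl)-2,2,7-trimethyl-4H-1,3-benzodioxine-4-carboxylic acid | OC(=O)[C@]1(C(=O)OCC)OC(C)(C)Oc2cc(C)ccc12
F2 | step 2 | ethyl 2-hydroxy-2-(2-hydroxy-4-methylphenyl)acetate (racemic) | CCOC(=O)C(O)c1ccc(C)cc1O
F3 | step 2 | ethyl 2,2,7-trimethyl-4H-1,3-benzodioxine-4-carboxylate (racemic) | CCOC(=O)C1OC(C)(C)Oc2cc(C)ccc12
F4 | step 7 | ethyl (R)-4-[(benzyloxy)methyl]-2,2,7-trimethyl-4H-1,3-benzodioxine-4-carboxylate | c3ccccc3COC[C@]1(C(=O)OCC)OC(C)(C)Oc2cc(C)ccc12
F5 | step 7 | [(S)-4-[(benzyloxy)methyl]-2,2,7-trimethyl-4H-1,3-benzodioxin-4-yl]methanol | c3ccccc3COC[C@]1(CO)OC(C)(C)Oc2cc(C)ccc12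
F6 | step 7 | [(R)-4-[(benzyloxy)methyl]-2,2,7-trimethyl-4H-1,3-benzodioxin-4-yl]methyl 2-methylpropanoate | c3ccccc3COC[C@]1(COC(=O)C(C)C)OC(C)(C)Oc2cc(C)ccc12
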